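**Retrosynthetic overview**
- The 8-formyl group comes from a C8 methyl ester (reduce, then oxidise); the three free phenols are unmasked last from methoxymethyl (MOM) ethers.
- Rings A and B are bought as benzene derivatives; ring C (the pyran) is the only ring built, closed late by an intramolecular Mitsunobu etherification (ring A phenol onto C2–OH).
- The C3–C4 bond is made by an Evans syn-aldol between a ring B arylacetyl oxazolidinone and a ring A benzaldehyde; this sets C3. The aldol hydroxyl at C4 is then removed by hydride reduction of an o-quinone methide.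
- Ring A aldehyde: from methyl 2,4,6-trihydroxybenzoate (4-O-methylation, mono-MOM protection, ortho-formylation, O-allylation).
- Ring B acid: from 4-bromoresorcinol (MOM protection, lithiation/prenylation between the two ethers, Br–Li exchange/ethylene oxide, oxidation).

Assumption: the target is the (3R)-isoflavan as drawn; methyl 2,4,6-trihydroxybenzoate, 4-bromoresorcinol and (4S)-4-benzyl-1,3-oxazolidin-2-one are bought.

**Route**

Step 1
Reactants: 1 methyl 2,4,6-trihydroxybenzoate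
Product: 2 methyl 2,6-dihydroxy-4-methoxybenzoate
Conditions: MeI (1.05 equiv), K2CO3 (1.0 equiv), acetone, 0 °C → rt
Reagents that add atoms: methyl iodide (SMILES: CI)
Why: Williamson etherification is selective for the 4-OH because it is the most acidic hydroxyl and the only one not hydrogen-bonded to the ester.

Step 2
Reactants: 2 methyl 2,6-dihydroxy-4-methoxybenzoate
Product: 3 methyl 2-hydroxy-4-methoxy-6-(methoxymethoxy)benzoate
Conditions: MOMCl (1.1 equiv), i-Pr2NEt (1.5 equiv), CH2Cl2, 0 °C → rt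
Reagents that add atoms: chloromethyl methyl ether (SMILES: COCCl)
Why: O-alkylation of a symmetric diol stops cleanly at the mono-ether because the remaining hydroxyl becomes the sole, strongly chelated hydrogen-bond donor to the ester.

Step 3
Reactants: 3 methyl 2-hydroxy-4-methoxy-6-(methoxymethoxy)benzoate
Product: 4 methyl 3-formyl-2-hydroxy-4-methoxy-6-(methoxymethoxy)benzoate
Conditions: MgCl2 (3 equiv), Et3N (6 equiv), (CH2O)n (8 equiv), MeCN, reflux
Reagents that add atoms: formaldehyde as paraformaldehyde (SMILES: C=O)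
Why: The magnesium phenoxide ortho-formylation (Casnati–Skattebøl) delivers the formyl group only ortho to the free phenol, and C3 is the single open ortho position, so the regiochemistry is fixed under base that spares the MOM ether.

Step 4
Reactants: 4 methyl 3-formyl-2-hydroxy-4-methoxy-6-(methoxymethoxy)benzoate
Product: 5 methyl 3-formyl-4-methoxy-6-(methoxymethoxy)-2-(prop-2-en-1-yloxy)benzoate
Conditions: allyl bromide (1.5 equiv), K2CO3 (2 equiv), DMF, 50 °C
Reagents that add atoms: allyl bromide (SMILES: C=CCBr)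
Why: Williamson allylation masks the future ring C oxygen with a group that survives the aldol and hydride steps and is later removed by palladium without acid.

Step 5
Reactants: 6 4-bromobenzene-1,3-diol
Product: 7 1-bromo-2,4-bis(methoxymethoxy)benzene
Conditions: MOMCl (2.5 equiv), i-Pr2NEt (3 equiv), CH2Cl2, 0 °C → rt
Reagents that add atoms: chloromethyl methyl ether (SMILES: COCCl)
Why: Standard acetal protection of both phenols installs the two directing groups needed for the metalation that follows.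

Step 6
Reactants: 7 1-bromo-2,4-bis(methoxymethoxy)benzene
Product: 10 1-bromo-2,4-bis(methoxymethoxy)-3-(3-methylbut-2-en-1-yl)benzene, via aryllithium 8 (not isolated), via arylcopper 9 (not isolated)
Conditions: LiN(i-Pr)2 (1.15 equiv), THF, −78 °C; CuBr·SMe2 (1.1 equiv), −78 → −40 °C; prenyl bromide (1.3 equiv), −40 °C → rt
Reagents that add atoms: prenyl bromide (SMILES: CC(C)=CCBr)
Why: Directed ortho-metalation with an amide base (no Br–Li exchange) removes the proton flanked by both MOM ethers, and the arylcopper couples with prenyl bromide by SN2 to give the linear prenyl group.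

Step 7
Reactants: 10 1-bromo-2,4-bis(methoxymethoxy)-3-(3-methylbut-2-en-1-yl)benzene
Product: 12 2-[2,4-bis(methoxymethoxy)-3-(3-methylbut-2-en-1-yl)phenyl]ethan-1-ol, via aryllithium 11 (not isolated)
Conditions: n-BuLi (1.05 equiv), THF, −78 °C; ethylene oxide (3 equiv), −78 °C → rt; H2O
Reagents that add atoms: ethylene oxide (SMILES: C1CO1)
Why: Bromine–lithium exchange is fast and site-specific at −78 °C, and epoxide opening by the aryllithium adds the two-carbon chain exactly where the bromine stood.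

Step 8
Reactants: 12 2-[2,4-bis(methoxymethoxy)-3-(3-methylbut-2-en-1-yl)phenyl]ethan-1-ol
Product: 14 2-[2,4-bis(methoxymethoxy)-3-(3-methylbut-2-en-1-yl)phenyl]acetic acid, via arylacetaldehyde 13 (not isolated)
Conditions: TEMPO (0.2 equiv), PhI(OAc)2 (2.2 equiv), MeCN/H2O 1:1, rt
Reagents that add atoms: water (SMILES: O)
Why: Oxoammonium-mediated oxidation takes the primary alcohol through the aldehyde hydrate to the acid without chlorine-based oxidants, so the prenyl alkene and the electron-rich ring are left alone.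

Step 9
Reactants: 14 2-[2,4-bis(methoxymethoxy)-3-(3-methylbut-2-en-1-yl)phenyl]acetic acid; 15 (4S)-4-benzyl-1,3-oxazolidin-2-one
Product: 17 (4S)-4-benzyl-3-{2-[2,4-bis(methoxymethoxy)-3-(3-methylbut-2-en-1-yl)phenyl]acetyl}-1,3-oxazolidin-2-one, via mixed anhydride 16 (not isolated)
Conditions: t-BuCOCl (1.1 equiv), Et3N (2.5 equiv), THF, −20 °C; then 15 (1.0 equiv), LiCl (1.1 equiv), −20 °C → rt
Reagents that add atoms: none
Why: N-acylation through the pivalic mixed anhydride is regioselective for the unhindered acyl carbon and runs under conditions too mild to enolise or racemise anything.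

Step 10
Reactants: 17 (4S)-4-benzyl-3-{2-[2,4-bis(methoxymethoxy)-3-(3-methylbut-2-en-1-yl)phenyl]acetyl}-1,3-oxazolidin-2-one; 5 methyl 3-formyl-4-methoxy-6-(methoxymethoxy)-2-(prop-2-en-1-yloxy)benzoate
Product: 19 methyl 3-{(1S,2S)-3-[(4S)-4-benzyl-2-oxo-1,3-oxazolidin-3-yl]-2-[2,4-bis(methoxymethoxy)-3-(3-methylbut-2-en-1-yl)phenyl]-1-hydroxy-3-oxopropyl}-4-methoxy-6-(methoxymethoxy)-2-(prop-2-en-1-yloxy)benzoate, via boron enolate 18 (not isolated)
Conditions: n-Bu2BOTf (1.2 equiv), i-Pr2NEt (1.4 equiv), CH2Cl2, −78 → 0 °C; 5 (0.85 equiv), −78 → 0 °C; pH 7 phosphate buffer, MeOH, 30% H2O2, 0 °C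
Reagents that add atoms: none
Why: In this Evans syn-aldol the (Z)-boron enolate reacts through a Zimmerman–Traxler chair on the face away from the auxiliary benzyl group, setting the (2S) α-centre (the future C3, R in the target) and the (1S) carbinol centre (removed later), with minor diastereomers separated by chromatography; the ester on ring A makes the hindered aldehyde more electrophilic.

Step 11
Reactants: 19 methyl 3-{(1S,2S)-3-[(4S)-4-benzyl-2-oxo-1,3-oxazolidin-3-yl]-2-[2,4-bis(methoxymethoxy)-3-(3-methylbut-2-en-1-yl)phenyl]-1-hydroxy-3-oxopropyl}-4-methoxy-6-(methoxymethoxy)-2-(prop-2-en-1-yloxy)benzoate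
Product: 20 methyl 3-{(1S,2R)-1,3-dihydroxy-2-[2,4-bis(methoxymethoxy)-3-(3-methylbut-2-en-1-yl)phenyl]propyl}-4-methoxy-6-(methoxymethoxy)-2-(prop-2-en-1-yloxy)benzoate
Conditions: LiBH4 (2 equiv), MeOH (2 equiv), THF, 0 °C; 1 M NaOH
Reagents that add atoms: none
Why: Reductive cleavage of the activated imide carbonyl by LiBH4 is much faster than attack on the doubly ortho-substituted, electron-rich aryl ester, and it releases the auxiliary without touching the α-centre (the descriptor changes to R only through CIP priorities).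

Step 12
Reactants: 20 methyl 3-{(1S,2R)-1,3-dihydroxy-2-[2,4-bis(methoxymethoxy)-3-(3-methylbut-2-en-1-yl)phenyl]propyl}-4-methoxy-6-(methoxymethoxy)-2-(prop-2-en-1-yloxy)benzoate
Product: 21 methyl 3-{(1S,2R)-1,3-diacetoxy-2-[2,4-bis(methoxymethoxy)-3-(3-methylbut-2-en-1-yl)phenyl]propyl}-4-methoxy-6-(methoxymethoxy)-2-(prop-2-en-1-yloxy)benzoate
Conditions: Ac2O (4 equiv), pyridine, DMAP (0.1 equiv), CH2Cl2, rt
Reagents that add atoms: acetic anhydride (SMILES: CC(=O)OC(C)=O)
Why: DMAP-catalysed acylation turns the benzylic hydroxyl into a leaving group and masks the primary alcohol, and the benzylic acetate is stable because the ring ester tempers ionisation.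

Step 13
Reactants: 21 methyl 3-{(1S,2R)-1,3-diacetoxy-2-[2,4-bis(methoxymethoxy)-3-(3-methylbut-2-en-1-yl)phenyl]propyl}-4-methoxy-6-(methoxymethoxy)-2-(prop-2-en-1-yloxy)benzoate
Product: 24 methyl 3-{(2R)-3-acetoxy-2-[2,4-bis(methoxymethoxy)-3-(3-methylbut-2-en-1-yl)phenyl]propyl}-2-hydroxy-4-methoxy-6-(methoxymethoxy)benzoate, via phenoxide 22 (not isolated), via quinone methide 23 (not isolated)
Conditions: Pd(PPh3)4 (5 mol%), NaBH4 (4 equiv), THF, 0 °C → rt
Reagents that add atoms: none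
Why: Zerovalent palladium with hydride cleaves the allyl ether (Tsuji–Trost type deallylation), the liberated phenoxide expels the ortho benzylic acetate to give an o-quinone methide, and borohydride adds 1,4 to it, so the C4 oxygen is removed under basic conditions that spare the MOM ethers, the prenyl group and the C3 centre.

Step 14
Reactants: 24 methyl 3-{(2R)-3-acetoxy-2-[2,4-bis(methoxymethoxy)-3-(3-methylbut-2-en-1-yl)phenyl]propyl}-2-hydroxy-4-methoxy-6-(methoxymethoxy)benzoate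
Product: 25 methyl 2-hydroxy-3-{(2R)-3-hydroxy-2-[2,4-bis(methoxymethoxy)-3-(3-methylbut-2-en-1-yl)phenyl]propyl}-4-methoxy-6-(methoxymethoxy)benzoate
Conditions: K2CO3, MeOH, rt
Reagents that add atoms: none
Why: Base-catalysed transesterification removes the primary acetate, while the aryl methyl ester is degenerate towards methoxide.

Step 15
Reactants: 25 methyl 2-hydroxy-3-{(2R)-3-hydroxy-2-[2,4-bis(methoxymethoxy)-3-(3-methylbut-2-en-1-yl)phenyl]propyl}-4-methoxy-6-(methoxymethoxy)benzoate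
Product: 26 methyl (3R)-3-[2,4-bis(methoxymethoxy)-3-(3-methylbut-2-en-1-yl)phenyl]-5-methoxy-7-(methoxymethoxy)-3,4-dihydro-2H-chromene-8-carboxylate
Conditions: PPh3 (1.5 equiv), DIAD (1.5 equiv), THF (0.02 M), 0 °C → rt
Reagents that add atoms: none
Why: Intramolecular Mitsunobu etherification closes ring C by 6-exo displacement at the primary carbon by the only free phenol, so the C3 centre is not involved.

Step 16
Reactants: 26 methyl (3R)-3-[2,4-bis(methoxymethoxy)-3-(3-methylbut-2-en-1-yl)phenyl]-5-methoxy-7-(methoxymethoxy)-3,4-dihydro-2H-chromene-8-carboxylate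
Product: 27 {(3R)-3-[2,4-bis(methoxymethoxy)-3-(3-methylbut-2-en-1-yl)phenyl]-5-methoxy-7-(methoxymethoxy)-3,4-dihydro-2H-chromen-8-yl}methanol
Conditions: LiAlH4 (3 equiv), THF, 0 °C → rt; H2O/NaOH work-up
Reagents that add atoms: none
Why: LiAlH4 is strong enough to reduce the hindered 2,6-dioxygenated benzoate, and the basic work-up protects the acid-sensitive trioxygenated benzylic alcohol.

Step 17
Reactants: 27 {(3R)-3-[2,4-bis(methoxymethoxy)-3-(3-methylbut-2-en-1-yl)phenyl]-5-methoxy-7-(methoxymethoxy)-3,4-dihydro-2H-chromen-8-yl}methanol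
Product: 28 (3R)-3-[2,4-bis(methoxymethoxy)-3-(3-methylbut-2-en-1-yl)phenyl]-5-methoxy-7-(methoxymethoxy)-3,4-dihydro-2H-chromene-8-carbaldehyde
Conditions: activated MnO2 (15 equiv), CH2Cl2, rt
Reagents that add atoms: none
Why: MnO2 oxidises only the benzylic alcohol and stops at the aldehyde under neutral conditions.

Step 18
Reactants: 28 (3R)-3-[2,4-bis(methoxymethoxy)-3-(3-methylbut-2-en-1-yl)phenyl]-5-methoxy-7-(methoxymethoxy)-3,4-dihydro-2H-chromene-8-carbaldehyde
Product: 29 (3R)-3-[2,4-dihydroxy-3-(3-methylbut-2-en-1-yl)phenyl]-7-hydroxy-5-methoxy-3,4-dihydro-2H-chromene-8-carbaldehyde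
Conditions: HCl (0.5 M) in MeOH/THF 4:1, 40 °C, monitored; NaHCO3 quench
Reagents that add atoms: none
Why: Acid-catalysed transacetalisation to methanol removes all three MOM groups, and dilute acid at mild temperature is used to stay below the threshold for prenyl–phenol cyclisation; the aryl methyl ether and C3 are inert.

**Compound list**

1 | methyl 2,4,6-trihydroxybenzoate | COC(=O)c1c(O)cc(O)cc1O | starting material
2 | methyl 2,6-dihydroxy-4-methoxybenzoate | COC(=O)c1c(O)cc(OC)cc1O | intermediate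
3 | methyl 2-hydroxy-4-methoxy-6-(methoxymethoxy)benzoate | COC(=O)c1c(O)cc(OC)cc1OCOC | intermediate
4 | methyl 3-formyl-2-hydroxy-4-methoxy-6-(methoxymethoxy)benzoate | COC(=O)c1c(O)c(C=O)c(OC)cc1OCOC | intermediate
5 | methyl 3-formyl-4-methoxy-6-(methoxymethoxy)-2-(prop-2-en-1-yloxy)benzoate | COC(=O)c1c(OCC=C)c(C=O)c(OC)cc1OCOC | intermediate
6 | 4-bromobenzene-1,3-diol (4-bromoresorcinol) | Oc1ccc(Br)c(O)c1 | starting material
7 | 1-bromo-2,4-bis(methoxymethoxy)benzene | COCOc1ccc(Br)c(OCOC)c1 | intermediate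
8 | [3-bromo-2,6-bis(methoxymethoxy)phenyl]lithium (not isolated) | [Li]c1c(OCOC)ccc(Br)c1OCOC | intermediate
9 | [3-bromo-2,6-bis(methoxymethoxy)phenyl]copper (not isolated) | [Cu]c1c(OCOC)ccc(Br)c1OCOC | intermediate
10 | 1-bromo-2,4-bis(methoxymethoxy)-3-(3-methylbut-2-en-1-yl)benzene | CC(C)=CCc1c(OCOC)ccc(Br)c1OCOC | intermediate
11 | [2,4-bis(methoxymethoxy)-3-(3-methylbut-2-en-1-yl)phenyl]lithium (not isolated) | [Li]c1ccc(OCOC)c(CC=C(C)C)c1OCOC | intermediate
12 | 2-[2,4-bis(methoxymethoxy)-3-(3-methylbut-2-en-1-yl)phenyl]ethan-1-ol | OCCc1ccc(OCOC)c(CC=C(C)C)c1OCOC | intermediate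
13 | 2-[2,4-bis(methoxymethoxy)-3-(3-methylbut-2-en-1-yl)phenyl]acetaldehyde (not isolated) | O=CCc1ccc(OCOC)c(CC=C(C)C)c1OCOC | intermediate
14 | 2-[2,4-bis(methoxymethoxy)-3-(3-methylbut-2-en-1-yl)phenyl]acetic acid | OC(=O)Cc1ccc(OCOC)c(CC=C(C)C)c1OCOC | intermediate
15 | (4S)-4-benzyl-1,3-oxazolidin-2-one | O=C1N[C@@H](Cc2ccccc2)CO1 | starting material
16 | 2-[2,4-bis(methoxymethoxy)-3-(3-methylbut-2-en-1-yl)phenyl]acetic 2,2-dimethylpropanoic anhydride (not isolated) | CC(C)(C)C(=O)OC(=O)Cc1ccc(OCOC)c(CC=C(C)C)c1OCOC | intermediate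
17 | (4S)-4-benzyl-3-{2-[2,4-bis(methoxymethoxy)-3-(3-methylbut-2-en-1-yl)phenyl]acetyl}-1,3-oxazolidin-2-one | O=C1OC[C@H](Cc2ccccc2)N1C(=O)Cc1ccc(OCOC)c(CC=C(C)C)c1OCOC | intermediate
18 | (Z)-dibutylboron enolate of 17 (not isolated) | O=C1OC[C@H](Cc2ccccc2)N1/C(OB(CCCC)CCCC)=C/c1ccc(OCOC)c(CC=C(C)C)c1OCOC | intermediate
19 | methyl 3-{(1S,2S)-3-[(4S)-4-benzyl-2-oxo-1,3-oxazolidin-3-yl]-2-[2,4-bis(methoxymethoxy)-3-(3-methylbut-2-en-1-yl)phenyl]-1-hydroxy-3-oxopropyl}-4-methoxy-6-(methoxymethoxy)-2-(prop-2-en-1-yloxy)benzoate | O=C1OC[C@H](Cc2ccccc2)N1C(=O)[C@@H](c1ccc(OCOC)c(CC=C(C)C)c1OCOC)[C@H](O)c1c(OC)cc(OCOC)c(C(=O)OC)c1OCC=C | intermediate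
20 | methyl 3-{(1S,2R)-1,3-dihydroxy-2-[2,4-bis(methoxymethoxy)-3-(3-methylbut-2-en-1-yl)phenyl]propyl}-4-methoxy-6-(methoxymethoxy)-2-(prop-2-en-1-yloxy)benzoate | OC[C@@H](c1ccc(OCOC)c(CC=C(C)C)c1OCOC)[C@H](O)c1c(OC)cc(OCOC)c(C(=O)OC)c1OCC=C | intermediate
21 | methyl 3-{(1S,2R)-1,3-diacetoxy-2-[2,4-bis(methoxymethoxy)-3-(3-methylbut-2-en-1-yl)phenyl]propyl}-4-methoxy-6-(methoxymethoxy)-2-(prop-2-en-1-yloxy)benzoate | CC(=O)OC[C@@H](c1ccc(OCOC)c(CC=C(C)C)c1OCOC)[C@H](OC(C)=O)c1c(OC)cc(OCOC)c(C(=O)OC)c1OCC=C | intermediate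
22 | sodium 2-{(1S,2R)-1,3-diacetoxy-2-[2,4-bis(methoxymethoxy)-3-(3-methylbut-2-en-1-yl)phenyl]propyl}-3-methoxy-6-(methoxycarbonyl)-5-(methoxymethoxy)phenolate (not isolated) | CC(=O)OC[C@@H](c1ccc(OCOC)c(CC=C(C)C)c1OCOC)[C@H](OC(C)=O)c1c(OC)cc(OCOC)c(C(=O)OC)c1[O-].[Na+] | intermediate
23 | methyl 5-{(2R)-3-acetoxy-2-[2,4-bis(methoxymethoxy)-3-(3-methylbut-2-en-1-yl)phenyl]propylidene}-4-methoxy-2-(methoxymethoxy)-6-oxocyclohexa-1,3-diene-1-carboxylate (not isolated; geometry of the exocyclic alkene not controlled and lost on reduction) | COC(=O)C1=C(OCOC)C=C(OC)C(=C[C@H](c2ccc(OCOC)c(CC=C(C)C)c2OCOC)COC(C)=O)C1=O | intermediate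
24 | methyl 3-{(2R)-3-acetoxy-2-[2,4-bis(methoxymethoxy)-3-(3-methylbut-2-en-1-yl)phenyl]propyl}-2-hydroxy-4-methoxy-6-(methoxymethoxy)benzoate | CC(=O)OC[C@@H](c1ccc(OCOC)c(CC=C(C)C)c1OCOC)Cc1c(OC)cc(OCOC)c(C(=O)OC)c1O | intermediate
25 | methyl 2-hydroxy-3-{(2R)-3-hydroxy-2-[2,4-bis(methoxymethoxy)-3-(3-methylbut-2-en-1-yl)phenyl]propyl}-4-methoxy-6-(methoxymethoxy)benzoate | OC[C@@H](c1ccc(OCOC)c(CC=C(C)C)c1OCOC)Cc1c(OC)cc(OCOC)c(C(=O)OC)c1O | intermediate
26 | methyl (3R)-3-[2,4-bis(methoxymethoxy)-3-(3-methylbut-2-en-1-yl)phenyl]-5-methoxy-7-(methoxymethoxy)-3,4-dihydro-2H-chromene-8-carboxylate | COC(=O)c1c(OCOC)cc(OC)c2c1OC[C@@H](c1ccc(OCOC)c(CC=C(C)C)c1OCOC)C2 | intermediate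
27 | {(3R)-3-[2,4-bis(methoxymethoxy)-3-(3-methylbut-2-en-1-yl)phenyl]-5-methoxy-7-(methoxymethoxy)-3,4-dihydro-2H-chromen-8-yl}methanol | OCc1c(OCOC)cc(OC)c2c1OC[C@@H](c1ccc(OCOC)c(CC=C(C)C)c1OCOC)C2 | intermediate
28 | (3R)-3-[2,4-bis(methoxymethoxy)-3-(3-methylbut-2-en-1-yl)phenyl]-5-methoxy-7-(methoxymethoxy)-3,4-dihydro-2H-chromene-8-carbaldehyde | O=Cc1c(OCOC)cc(OC)c2c1OC[C@@H](c1ccc(OCOC)c(CC=C(C)C)c1OCOC)C2 | intermediate
29 | (3R)-3-[2,4-dihydroxy-3-(3-methylbut-2-en-1-yl)phenyl]-7-hydroxy-5-methoxy-3,4-dihydro-2H-chromene-8-carbaldehyde | COc1cc(O)c(C=O)c2c1C[C@H](c1ccc(O)c(CC=C(C)C)c1O)CO2 | target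

**Step count and risks**

Total steps: 18. Longest linear sequence: 14 steps (6 → 29, steps 5–18); the ring A branch (1 → 5) is 4 steps.

Most likely to fail:

Step 10 (aldol between a bulky arylacetyl enolate and a 2,6-disubstituted benzaldehyde; slow addition or retro-aldol). The fallback sets out from 14 and 5 and comes back at 25. Acid 14 and aldehyde 5 are condensed under Perkin conditions (Ac2O, Et3N, 110 °C) to the (E)-2,3-diarylacrylic acid F1. Carboxylate-directed asymmetric hydrogenation with Ru(OAc)2[(S)-BINAP] (H2 50 bar, MeOH) reduces only the conjugated alkene and gives the (R)-2,3-diarylpropanoic acid F2. The sense of induction is assigned by analogy with tiglic acid and must be confirmed by chiral HPLC; the enantiomeric purity can be raised by crystallising the 1-phenylethylamine salt, made with whichever enantiomer of the amine deposits the (R)-acid. Activation with ClCO2Et and N-methylmorpholine (THF, −10 °C) gives the mixed ethyl carbonic anhydride F3, which NaBH4 reduces in the same flask to the primary alcohol F4. Deallylation with Pd(PPh3)4/NaBH4 then gives 25, and the route continues at step 15.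

Step 13 (the deallylation/quinone methide/hydride cascade; the phenoxide may instead pick up an acetyl group, or the quinone methide may tautomerise to a styrene). The fallback sets out from 20 and comes back at 26. The allyl ether of 20 is removed with Pd(PPh3)4 and K2CO3 in MeOH to give the phenol diol F5. Mitsunobu cyclisation (PPh3, DIAD, THF) closes ring C first, at the primary hydroxyl, to give the isoflavan-4-ol F6. The 4-hydroxyl is then removed by ionic hydrogenation (Et3SiH, BF3·OEt2, CH2Cl2, −78 °C) to give 26; the low temperature is needed to spare the MOM ethers and the prenyl group.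

Step 18 (acid next to a prenyl group flanked by two phenols, and next to an electron-rich salicylaldehyde; risk of chroman formation or condensation). The fallback sets out from 26 and comes back at 29. With no aldehyde present, the MOM groups of 26 are cleaved with ZnBr2 and n-PrSH (CH2Cl2, 0 °C) to the triphenol ester F7. Silylation (t-BuMe2SiCl, imidazole, DMF) gives the tris(silyl ether) ester F8, i-Bu2AlH (CH2Cl2, −78 → 0 °C) gives the benzylic alcohol F9, and MnO2 gives the aldehyde F10. Bu4NF buffered with AcOH (THF, 0 °C) then releases 29 without any protic acid step.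

**Further compounds**

F1 | step 10 | (2E)-2-[2,4-bis(methoxymethoxy)-3-(3-methylbut-2-en-1-yl)phenyl]-3-[6-methoxy-3-(methoxycarbonyl)-4-(methoxymethoxy)-2-(prop-2-en-1-yloxy)phenyl]prop-2-enoic acid | OC(=O)/C(c1ccc(OCOC)c(CC=C(C)C)c1OCOC)=C/c1c(OC)cc(OCOC)c(C(=O)OC)c1OCC=C
F2 | step 10 | (2R)-2-[2,4-bis(methoxymethoxy)-3-(3-methylbut-2-en-1-yl)phenyl]-3-[6-methoxy-3-(methoxycarbonyl)-4-(methoxymethoxy)-2-(prop-2-en-1-yloxy)phenyl]propanoic acid | OC(=O)[C@@H](c1ccc(OCOC)c(CC=C(C)C)c1OCOC)Cc1c(OC)cc(OCOC)c(C(=O)OC)c1OCC=C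
F3 | step 10 | (2R)-2-[2,4-bis(methoxymethoxy)-3-(3-methylbut-2-en-1-yl)phenyl]-3-[6-methoxy-3-(methoxycarbonyl)-4-(methoxymethoxy)-2-(prop-2-en-1-yloxy)phenyl]propanoic ethyl carbonic anhydride | CCOC(=O)OC(=O)[C@@H](c1ccc(OCOC)c(CC=C(C)C)c1OCOC)Cc1c(OC)cc(OCOC)c(C(=O)OC)c1OCC=C
F4 | step 10 | methyl 3-{(2R)-3-hydroxy-2-[2,4-bis(methoxymethoxy)-3-(3-methylbut-2-en-1-yl)phenyl]propyl}-4-methoxy-6-(methoxymethoxy)-2-(prop-2-en-1-yloxy)benzoate | OC[C@@H](c1ccc(OCOC)c(CC=C(C)C)c1OCOC)Cc1c(OC)cc(OCOC)c(C(=O)OC)c1OCC=C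
F5 | step 13 | methyl 3-{(1S,2R)-1,3-dihydroxy-2-[2,4-bis(methoxymethoxy)-3-(3-methylbut-2-en-1-yl)phenyl]propyl}-2-hydroxy-4-methoxy-6-(methoxymethoxy)benzoate | OC[C@@H](c1ccc(OCOC)c(CC=C(C)C)c1OCOC)[C@H](O)c1c(OC)cc(OCOC)c(C(=O)OC)c1O
F6 | step 13 | methyl (3R,4S)-3-[2,4-bis(methoxymethoxy)-3-(3-methylbut-2-en-1-yl)phenyl]-4-hydroxy-5-methoxy-7-(methoxymethoxy)-3,4-dihydro-2H-chromene-8-carboxylate | COC(=O)c1c(OCOC)cc(OC)c2c1OC[C@@H](c1ccc(OCOC)c(CC=C(C)C)c1OCOC)[C@@H]2O
F7 | step 18 | methyl (3R)-3-[2,4-dihydroxy-3-(3-methylbut-2-en-1-yl)phenyl]-7-hydroxy-5-methoxy-3,4-dihydro-2H-chromene-8-carboxylate | COC(=O)c1c(O)cc(OC)c2c1OC[C@@H](c1ccc(O)c(CC=C(C)C)c1O)C2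
F8 | step 18 | methyl (3R)-3-[2,4-bis(tert-butyldimethylsilyloxy)-3-(3-methylbut-2-en-1-yl)phenyl]-7-(tert-butyldimethylsilyloxy)-5-methoxy-3,4-dihydro-2H-chromene-8-carboxylate | COC(=O)c1c(O[Si](C)(C)C(C)(C)C)cc(OC)c2c1OC[C@@H](c1ccc(O[Si](C)(C)C(C)(C)C)c(CC=C(C)C)c1O[Si](C)(C)C(C)(C)C)C2
F9 | step 18 | {(3R)-3-[2,4-bis(tert-butyldimethylsilyloxy)-3-(3-methylbut-2-en-1-yl)phenyl]-7-(tert-butyldimethylsilyloxy)-5-methoxy-3,4-dihydro-2H-chromen-8-yl}methanol | OCc1c(O[Si](C)(C)C(C)(C)C)cc(OC)c2c1OC[C@@H](c1ccc(O[Si](C)(C)C(C)(C)C)c(CC=C(C)C)c1O[Si](C)(C)C(C)(C)C)C2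
F10 | step 18 | (3R)-3-[2,4-bis(tert-butyldimethylsilyloxy)-3-(3-methylbut-2-en-1-yl)phenyl]-7-(tert-butyldimethylsilyloxy)-5-methoxy-3,4-dihydro-2H-chromene-8-carbaldehyde | O=Cc1c(O[Si](C)(C)C(C)(C)C)cc(OC)c2c1OC[C@@H](c1ccc(O[Si](C)(C)C(C)(C)C)c(CC=C(C)C)c1O[Si](C)(C)C(C)(C)C)C2
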